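**Retrosynthetic overview**
1. Numbering used here: ring A (cyclohexane) = C1 (ethyl), C2 (methyl), C3 (aryl ring C), C4 (methyl), C5 (aryl ring D), C6 (spiro carbon, shared with dienone ring B).
2. Last disconnection, C5–C6: ring A is closed last and ring B is dearomatised in the same step, by ipso attack of the 2,4,5-trimethoxyphenyl group on C1 at a C5 benzylic cation with loss of the para O-methyl group; the precursor is open-chain ether 17.
3. Key disconnection, C2–C3 and C4–C5 at once: three-component coupling of boronic ester 6 (C1–C2), alkenyllithium 13 (C3=C4 with ring C) and oxocarbenium ion 15 (C5 with ring D) through an electrophile-induced 1,2-metallate shift; boron on C3 is then exchanged for hydrogen.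
4. Enabling feature: C3–C4 is an aryl-propene unit (C3 bears ring C, C4 the methyl group), so C3 can carry boron and receive the migrating C2 while C4 is the nucleophilic terminus; C5 is benzylic to the electron-rich ring D, so it can be an oxygen-stabilised cation in steps 6 and 8.
5. Fragments: 6 from α-asarone (Cu-catalysed hydroboration sets C1, sparteine-controlled homologation sets C2), 10 from aryl iodide 7 and propyne, 12 from aldehyde 11.

Key step: step 6

Assumption: the target SMILES defines six stereocentres but not the rotamer about the bond from C5 to ring D, which is hindered next to the spiro centre; step 8 is expected to give both rotamers, and the one corresponding to tatanan B would be separated by chromatography.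

**Step 1**
Reactants: 1 α-asarone
Product: 2 (S)-4,4,5,5-tetramethyl-2-[1-(2,4,5-trimethoxyphenyl)propyl]-1,3,2-dioxaborolane
Conditions: CuCl (3 mol%), NaOtBu (6 mol%), (S,S,R,R)-TangPhos (3.3 mol%), HBpin (1.2 equiv), toluene, rt
Reagents that add atoms: pinacolborane, [H]B1OC(C)(C)C(C)(C)O1
Why: Copper-hydride-catalysed asymmetric hydroboration of a β-alkyl vinylarene, in which the ligand-bound copper hydride adds across the E-olefin with copper on the benzylic carbon and exchange with HBpin gives the benzylic boronic ester, so the ligand sets C1 as (S); the mirror-image ligand is taken if a small-scale test on this ortho-methoxy substrate shows the opposite sense.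

**Step 2**
Reactants: 2 (S)-benzylic boronic ester; 3 ethyl 2,4,6-triisopropylbenzoate
Product: 6 4,4,5,5-tetramethyl-2-[(2S,3R)-3-(2,4,5-trimethoxyphenyl)pentan-2-yl]-1,3,2-dioxaborolane, via lithiated benzoate 4 (not isolated), via boronate complex 5 (not isolated)
Conditions: 3, (+)-sparteine, sBuLi, Et2O, −78 °C; then 2, −78 °C → 35 °C; aq NH4Cl
Reagents that add atoms: none
Why: Reagent-controlled lithiation–borylation homologation (Matteson-type 1,2-metallate rearrangement), in which (+)-sparteine-directed deprotonation gives (R)-carbenoid 4, borylation goes with retention, and the benzylic group migrates antiperiplanar to the benzoate with inversion at the carbenoid carbon and retention at C1, so C2 is set as (S) by the reagent alone.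

**Step 3**
Reactants: 7 1-iodo-2,4,5-trimethoxybenzene; 8 propyne
Product: 9 1,2,4-trimethoxy-5-(prop-1-yn-1-yl)benzene
Conditions: PdCl2(PPh3)2 (2 mol%), CuI (4 mol%), Et3N, THF, rt, sealed vessel
Reagents that add atoms: none
Why: Sonogashira coupling of an aryl iodide with a terminal alkyne, which tolerates the electron-rich ring and forms no stereocentre.

**Step 4**
Reactants: 9 1,2,4-trimethoxy-5-(prop-1-yn-1-yl)benzene
Product: 10 (E)-tributyl[1-(2,4,5-trimethoxyphenyl)prop-1-en-1-yl]stannane
Conditions: PdCl2(PPh3)2 (2 mol%), Bu3SnH (1.2 equiv, slow addition), THF, 0 °C → rt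
Reagents that add atoms: tributyltin hydride, CCCC[SnH](CCCC)CCCC
Why: Palladium-catalysed syn-hydrostannation of an aryl alkyl alkyne, in which the ortho-methoxy group directs tin to the aryl-bearing carbon and syn addition puts tin cis to the new vinylic hydrogen, so ring C and the methyl group end up cis, the olefin geometry that step 6 needs.

**Step 5**
Reactants: 11 2,4,5-trimethoxybenzaldehyde
Product: 12 1-(dimethoxymethyl)-2,4,5-trimethoxybenzene
Conditions: HC(OMe)3, MeOH, TsOH (1 mol%), rt; Et3N
Reagents that add atoms: trimethyl orthoformate, COC(OC)OC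
Why: Acid-catalysed acetalisation of an aromatic aldehyde driven by the orthoformate as water scavenger.

**Step 6**
Reactants: 10 (E)-alkenylstannane; 6 (2S,3R)-boronic ester; 12 dimethyl acetal
Product: 16 2-[(2R,3S,4S,5R)-1-methoxy-2,4-dimethyl-1,3,5-tris(2,4,5-trimethoxyphenyl)heptan-3-yl]-4,4,5,5-tetramethyl-1,3,2-dioxaborolane (both epimers at the methoxy-bearing carbon), via alkenyllithium 13 (not isolated), via alkenylboronate complex 14 (not isolated), via oxocarbenium triflate 15 (not isolated)
Conditions: 10, nBuLi, THF, −78 °C; then 6, −78 °C; then 15 (from 12 and TMSOTf 0.95 equiv, CH2Cl2, −78 °C), −78 → −40 °C; aq NaHCO3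
Reagents that add atoms: none
Why: Proposed new method: the β-carbon C4 of the electron-rich alkenylboronate complex 14 attacks the oxocarbenium carbon C5 of 15 while the C2 group migrates from boron to C3 antiperiplanar to the new C4–C5 bond, so both bonds form in one 1,2-metallate event; the closest known reaction type is the electrophile-induced (Zweifel-type, conjunctive) 1,2-metallate rearrangement of alkenylboronate complexes with carbenium and iminium electrophiles, not yet shown with an acetal-derived oxocarbenium ion or a 1-aryl-2-methylalkenyl group. No ring is closed. C3 and C4 are set relative to each other by the anti stereospecificity together with the olefin geometry of 13 (ring C cis to methyl, boron cis to hydrogen), which after boron-to-hydrogen exchange with retention gives the trans aryl/methyl pattern of ring A, and C2 migrates with retention. The step needs π-facial selectivity relative to C2, and the expected reactive conformer has the C1 arm of the migrating carbon anti to the boron–alkenyl bond, the C2 methyl group over the small C4–H edge and the C2 hydrogen toward the twisted ring C, which leads to the diastereomer drawn. C5 forms as an epimer mixture, which is harmless because C5 is ionised again in step 8. Attack at C4 and not at the arene rings is secured by the borate, which makes C4 the most nucleophilic carbon and C3 the migration terminus.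

**Step 7**
Reactants: 16 tertiary benzylic boronic ester
Product: 17 (2R,3S,4S,5R)-1-methoxy-2,4-dimethyl-1,3,5-tris(2,4,5-trimethoxyphenyl)heptane (both epimers at the methoxy-bearing carbon)
Conditions: TBAF·3H2O (3 equiv), toluene, 60 °C
Reagents that add atoms: none
Why: Fluoride-promoted stereoretentive protodeboronation of a tertiary benzylic boronic ester, in which fluoride forms the borate and water protonates the C–B bond from the front, so hydrogen takes the place of boron and C3 is fixed as (S).

**Step 8**
Reactants: 17 open-chain benzylic methyl ether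
Product: 20 tatanan B, via benzylic cation 18 (not isolated), via spirocyclic oxocarbenium ion 19 (not isolated)
Conditions: TfOH (10 mol%), H2O (5 equiv), (CF3)2CHOH/CH2Cl2 1:4, 0.005 M, −20 °C → rt; aq NaHCO3
Reagents that add atoms: water, O
Why: Dearomative ipso-Friedel–Crafts spirocyclisation, in which acid ionises the benzylic ether to cation 18, the ipso carbon C6 of ring B (activated by an ortho and a para methoxy group) attacks C5 through a chair with C1 ethyl, C3 aryl, C4 methyl and C5 aryl equatorial and C2 methyl axial, the methoxy-bearing ortho carbon of ring B turning away from the axial C2 methyl group, and water hydrolyses 19 to the dienone, which sets C5 and C6.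

**Compound list**
1 | α-asarone, (E)-1,2,4-trimethoxy-5-(prop-1-en-1-yl)benzene | C/C=C/c1cc(OC)c(OC)cc1OC | starting material
2 | (S)-4,4,5,5-tetramethyl-2-[1-(2,4,5-trimethoxyphenyl)propyl]-1,3,2-dioxaborolane | CC[C@@H](c1cc(OC)c(OC)cc1OC)B1OC(C)(C)C(C)(C)O1 | intermediate
3 | ethyl 2,4,6-triisopropylbenzoate | CCOC(=O)c1c(C(C)C)cc(C(C)C)cc1C(C)C | starting material
4 | (R)-1-lithioethyl 2,4,6-triisopropylbenzoate (sparteine complex) | C[C@@H]([Li])OC(=O)c1c(C(C)C)cc(C(C)C)cc1C(C)C | intermediate
5 | lithium [(1R)-1-(2,4,6-triisopropylbenzoyloxy)ethyl][(1S)-1-(2,4,5-trimethoxyphenyl)propyl](pinacolato)borate | [Li+].CC[C@@H](c1cc(OC)c(OC)cc1OC)[B-]1(OC(C)(C)C(C)(C)O1)[C@H](C)OC(=O)c1c(C(C)C)cc(C(C)C)cc1C(C)C | intermediate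
6 | 4,4,5,5-tetramethyl-2-[(2S,3R)-3-(2,4,5-trimethoxyphenyl)pentan-2-yl]-1,3,2-dioxaborolane | CC[C@@H](c1cc(OC)c(OC)cc1OC)[C@H](C)B1OC(C)(C)C(C)(C)O1 | intermediate
7 | 1-iodo-2,4,5-trimethoxybenzene | Ic1cc(OC)c(OC)cc1OC | starting material
8 | propyne | CC#C | starting material
9 | 1,2,4-trimethoxy-5-(prop-1-yn-1-yl)benzene | CC#Cc1cc(OC)c(OC)cc1OC | intermediate
10 | (E)-tributyl[1-(2,4,5-trimethoxyphenyl)prop-1-en-1-yl]stannane (tin cis to the vinylic hydrogen) | C/C=C(/[Sn](CCCC)(CCCC)CCCC)c1cc(OC)c(OC)cc1OC | intermediate
11 | 2,4,5-trimethoxybenzaldehyde | O=Cc1cc(OC)c(OC)cc1OC | starting material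
12 | 1-(dimethoxymethyl)-2,4,5-trimethoxybenzene | COC(OC)c1cc(OC)c(OC)cc1OC | intermediate
13 | (Z)-[1-(2,4,5-trimethoxyphenyl)prop-1-en-1-yl]lithium (lithium cis to the vinylic hydrogen) | C/C=C(/[Li])c1cc(OC)c(OC)cc1OC | intermediate
14 | lithium [(Z)-1-(2,4,5-trimethoxyphenyl)prop-1-en-1-yl][(2S,3R)-3-(2,4,5-trimethoxyphenyl)pentan-2-yl](pinacolato)borate | [Li+].CC[C@@H](c1cc(OC)c(OC)cc1OC)[C@H](C)[B-]1(OC(C)(C)C(C)(C)O1)/C(c1cc(OC)c(OC)cc1OC)=C/C | intermediate
15 | methoxy(2,4,5-trimethoxyphenyl)methylium triflate (O-methyl oxocarbenium salt) | C[O+]=Cc1cc(OC)c(OC)cc1OC.[O-]S(=O)(=O)C(F)(F)F | intermediate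
16 | 2-[(2R,3S,4S,5R)-1-methoxy-2,4-dimethyl-1,3,5-tris(2,4,5-trimethoxyphenyl)heptan-3-yl]-4,4,5,5-tetramethyl-1,3,2-dioxaborolane, both epimers at C1 of the heptane | CC[C@@H](c1cc(OC)c(OC)cc1OC)[C@H](C)[C@](B1OC(C)(C)C(C)(C)O1)(c1cc(OC)c(OC)cc1OC)[C@@H](C)C(OC)c1cc(OC)c(OC)cc1OC | intermediate
17 | (2R,3S,4S,5R)-1-methoxy-2,4-dimethyl-1,3,5-tris(2,4,5-trimethoxyphenyl)heptane, both epimers at C1 | CC[C@@H](c1cc(OC)c(OC)cc1OC)[C@H](C)[C@H](c1cc(OC)c(OC)cc1OC)[C@@H](C)C(OC)c1cc(OC)c(OC)cc1OC | intermediate
18 | benzylic cation from 17 (C5 cation stabilised by ring D) | CC[C@@H](c1cc(OC)c(OC)cc1OC)[C@H](C)[C@H](c1cc(OC)c(OC)cc1OC)[C@@H](C)[CH+]c1cc(OC)c(OC)cc1OC | intermediate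
19 | spirocyclic O-methyl oxocarbenium ion (O-methylated tatanan B) | CC[C@@H]1[C@H](C)[C@H](c2cc(OC)c(OC)cc2OC)[C@@H](C)[C@H](c2cc(OC)c(OC)cc2OC)[C@]12C=C(OC)C(=[O+]C)C=C2OC | intermediate
20 | tatanan B | CC[C@@H]1[C@H](C)[C@H](c2cc(OC)c(OC)cc2OC)[C@@H](C)[C@H](c2cc(OC)c(OC)cc2OC)[C@]12C=C(OC)C(=O)C=C2OC | target

**Step count and risks**
Total steps: 8. Longest linear sequence: 5 steps (1, 2, 6, 7, 8 or 3, 4, 6, 7, 8).

Most likely to fail:

Step 6. What may go wrong: poor π-facial selectivity in the 1,2-metallate shift (C3 and C4 formed in the wrong sense relative to C2), or attack of the oxocarbenium ion or of residual silyl triflate at a site other than C4. Fallback with known chemistry, from 11 and 6, rejoining at 16: the C3–C4–C5 part is made first and joined to 6 by stereospecific lithiation–borylation. Aldehyde 11 is crotylated with (Z)-crotyldiisopinocampheylborane of the handedness that gives syn-(1R,2S)-2-methyl-1-(2,4,5-trimethoxyphenyl)but-3-en-1-ol F1. Carbamoylation (NaH, iPr2NCOCl) gives the N,N-diisopropylcarbamate F2. Oxidative cleavage of the vinyl group (OsO4 cat., NaIO4, 2,6-lutidine) gives the α-methyl aldehyde F3. Addition of 7 after iodine–magnesium exchange (iPrMgCl·LiCl, −78 °C) gives the diaryl carbamate alcohol F4 as carbinol epimers, and O-methylation (NaH, MeI) gives the methyl ether carbamate F5. Lithiation of F5 at the carbamate-bearing benzylic carbon (sBuLi, Et2O, −78 °C, retention), borylation with 6 (retention) and 1,2-migration with inversion (MgBr2·OEt2, MeOH, warming) should give 16 with C2, C3 and C4 all fixed by the two partners.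

Step 7. What may go wrong: no reaction at the shielded boron atom, or loss of configuration at C3 under forcing conditions. Fallback, from 6, rejoining at 17: ring C is left out of the alkenyl partner and is introduced from boron instead of hydrogen. Under the conditions of step 6, 6 is combined with (Z)-prop-1-enyllithium (from commercial (Z)-1-bromopropene and tBuLi) and then with 15, which should give the secondary boronic ester F6 with boron in the place that ring C takes in 17. Addition of 7 after iodine–lithium exchange (nBuLi) to the boron atom, then an oxidant (NBS or DDQ), triggers 1,2-migration of C3 to the aryl carbon with retention and loss of the boron residue, a stereoretentive coupling of secondary boronic esters with electron-rich arenes, to give 17.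

Step 8. What may go wrong: partition of the cation between ipso attack and attack at the free ortho position of ring C (five-membered ring), loss of C4 configuration through reversible proton loss, or slow collapse of the spiro cation with return to the open cation. Fallback, from 17, rejoining at 20: the acid-equilibrated one-pot closure is replaced by an irreversible two-stage sequence without a proton source. Ionisation with TMSOTf and 2,6-di-tert-butyl-4-methylpyridine in CH2Cl2 at −78 °C is followed by transfer into NaOMe/MeOH at −78 °C, which captures the spiro cation as the spirocyclic dienone dimethyl ketal F7. Mild hydrolysis of F7 (wet silica gel, oxalic acid) then gives 20.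

**Further compounds**
F1 | step 6 | (1R,2S)-2-methyl-1-(2,4,5-trimethoxyphenyl)but-3-en-1-ol | O[C@@H](c1cc(OC)c(OC)cc1OC)[C@@H](C)C=C
F2 | step 6 | (1R,2S)-2-methyl-1-(2,4,5-trimethoxyphenyl)but-3-en-1-yl N,N-diisopropylcarbamate | CC(C)N(C(C)C)C(=O)O[C@@H](c1cc(OC)c(OC)cc1OC)[C@@H](C)C=C
F3 | step 6 | (1R,2R)-2-methyl-3-oxo-1-(2,4,5-trimethoxyphenyl)propyl N,N-diisopropylcarbamate | CC(C)N(C(C)C)C(=O)O[C@@H](c1cc(OC)c(OC)cc1OC)[C@@H](C)C=O
F4 | step 6 | (1R,2S)-3-hydroxy-2-methyl-1,3-bis(2,4,5-trimethoxyphenyl)propyl N,N-diisopropylcarbamate, both epimers at C3 | CC(C)N(C(C)C)C(=O)O[C@@H](c1cc(OC)c(OC)cc1OC)[C@@H](C)C(O)c1cc(OC)c(OC)cc1OC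
F5 | step 6 | (1R,2S)-3-methoxy-2-methyl-1,3-bis(2,4,5-trimethoxyphenyl)propyl N,N-diisopropylcarbamate, both epimers at C3 | CC(C)N(C(C)C)C(=O)O[C@@H](c1cc(OC)c(OC)cc1OC)[C@@H](C)C(OC)c1cc(OC)c(OC)cc1OC
F6 | step 7 | secondary boronic ester, the analogue of 16 that carries hydrogen in place of ring C on the boron-bearing carbon, both epimers at the methoxy-bearing carbon | CC[C@@H](c1cc(OC)c(OC)cc1OC)[C@H](C)[C@H](B1OC(C)(C)C(C)(C)O1)[C@@H](C)C(OC)c1cc(OC)c(OC)cc1OC
F7 | step 8 | tatanan B dimethyl ketal (spirocyclic 2,5-dimethoxycyclohexa-2,5-dienone dimethyl ketal) | CC[C@@H]1[C@H](C)[C@H](c2cc(OC)c(OC)cc2OC)[C@@H](C)[C@H](c2cc(OC)c(OC)cc2OC)[C@]12C=C(OC)C(OC)(OC)C=C2OC
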